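Watch the partner.

| flask | starting material | partner | protic impurity | free catalyst | time | remark |
|---|---|---|---|---|---|---|
| zeta | 0.10 M (fed, over 20 min) | 1.00 equiv | 2.00 mM | 0.05 mol% | 2.0 h | the fed solution adds 0.10 times the starting volume |
| epsilon | 0.10 M (fed, over 20 min) | 2.00 equiv | 2.00 mM | 0.05 mol% | 2.0 h | the fed solution adds 0.10 times the starting volume |
| eta | 0.10 M (fed, over 20 min) | 4.00 equiv | 2.00 mM | 0.05 mol% | 2.0 h | the fed solution adds 0.10 times the starting volume |

* part of the starting material that has reacted at the end, zeta
* part of the starting material that has reacted at the end, epsilon
* part of the starting material that has reacted at the end, eta
* what raising the equivalents of partner from its lowest to its highest value here does to the part of the starting material that has reacted (changes below 5 percentage points count as none) (it rises / it falls / no change)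

- what is said of released group includes idle adduct
- amounts are per litre of the starting volume; all of the dose is in the solution fed
- run time (zeta): 2.0 h

    starting material + free catalyst ⇌ catalyst intermediate A (K1 = 17 /M, k1 = 720 /M/s)
    partner + catalyst intermediate A → catalyst intermediate B (k2 = 30 /M/s)
    catalyst intermediate B → released group + catalyst intermediate C (k3 = 1.3 /s)
    catalyst intermediate C → catalyst intermediate D (k4 = 1.2 /s)
    catalyst intermediate D → free catalyst + product (k5 = 40 /s)
    partner + released group ⇌ idle adduct, settled at all times (K6 = 34 /M)
    partner + protic impurity → quenched reagent (k7 = 2.6 /M/s)
    released group → by-product carried off (k8 = 5.8 × 10⁻⁵ /s)

Partner, protic impurity and free catalyst stand in the flask, and starting material is dosed in. The impurity can take 2.00 mM of partner, so the budget of partner is smaller than its charge, and in zeta it falls below the starting material charged, which makes partner the limiting reagent there. Each turn of the cycle uses one partner and sets free one released group. But released group binds free partner in a fast balance, constant 34 /M, to give idle adduct, so a turn can take more than one partner from the free pool.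

We divide the rate at which partner leaves the free pool by the rate of turnover at the opening, where no released group stands yet, and time drops out. This leaves a price for the opening: one, plus the balance constant times c(partner) over one plus that same product. Once free released group stands in the flask the ratio changes form and sinks, and the loss of released group brings time back into it. At the opening of zeta the price is 1.77. Budget over price, per starting material charged, gives 55.3%; this is the reach, the part of the starting material that the budget pays for at the opening price.

So in zeta free partner should outlast the reach. Free partner and idle adduct together lose one partner per turn, which puts a ceiling at 98.0%. We expect zeta inside that window, and not close to its ceiling, since the partner-taking step slows with c(partner). For epsilon the reach is 106% and for eta 206%, so we expect both near completion and the conversion to rise.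

The forecast gave 76%, 99.7% and 100%, with the trend "it rises", holding that “the impurity and especially the released group tie up the partner”.

The simulation gives 73.7% for zeta, 98.2% for epsilon and >99.9% for eta; it rises, by 26 percentage points.

Zeta ended above its reach of 55.3% and below its ceiling, with 9.78% of its partner free. A neighbouring flask is zeta with 1.70 equiv of partner. The same reckoning gives an opening price of 1.85 and a reach of 90.7%. That flask ended at 94.9%, above its reach, with 5.1% of the starting material and 18% of the partner left.

(The constants belong to no real substance; the rest is arithmetic.)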